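I began with a division anyone can do: the partner charged over the starting material charged, e = 1.20, the partner budget per starting material. It comes from the recipe, and I used it as the cap on the partner taken up wherever partner is the limiting reagent.

| setting | alpha | theta | zeta | Sunday's | Thursday's | Friday's | Tuesday's |
|---|---|---|---|---|---|---|---|
| starting material | 0.40 M | 0.40 M | 0.80 M | 0.40 M | 0.40 M | 0.40 M | 0.40 M |
| partner | 0.24 M | 0.36 M | 0.48 M | 0.480 M | 0.480 M | 0.480 M | 0.480 M |
| temperature | 60 °C | 88 °C | 60 °C | 65 °C | 110 °C | 80 °C | 95 °C |
| remark | run made earlier | run made earlier | run made earlier |  |  |  |  |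
| time |  |  |  | 3.0 h | 3.0 h | 3.0 h | 3.0 h |

alpha run (percent of the starting material charged)

| time / h | mono adduct / % | double product / % |
|---|---|---|
| 0.250 | 1.1 | 0 |
| 0.500 | 2.2 | 0 |
| 1.00 | 3.0 | 0 |
| 2.00 | 6.3 | 0 |
| 4.00 | 11.5 | 0.3 |

theta run (percent of the starting material charged)

| time / min | mono adduct / % | double product / % |
|---|---|---|
| 6.00 | 6.0 | 0 |
| 15.0 | 14.5 | 1.1 |
| 30.0 | 22.0 | 1.7 |
| 50.0 | 29.6 | 3.2 |
| 80.0 | 35.1 | 4.0 |

zeta run (percent of the starting material charged)

| time / h | mono adduct / % | double product / % |
|---|---|---|
| 0.333 | 2.0 | 0.2 |
| 0.833 | 6.2 | 0 |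
| 1.50 | 9.9 | 0.1 |
| 2.50 | 12.6 | 0.1 |
| 4.00 | 19.9 | 0.7 |

(readings scatter by 0.5 percentage points)

* the best flask by share of mono adduct in all that became mono adduct or double product or triple product or tetra adduct; "all alike" if 1.5 percentage points covers them all (Sunday's / Thursday's / Friday's / Tuesday's / all alike)
* share of mono adduct in all that became mono adduct or double product or triple product or tetra adduct, Sunday's
* share of mono adduct in all that became mono adduct or double product or triple product or tetra adduct, Thursday's
* share of mono adduct in all that became mono adduct or double product or triple product or tetra adduct, Friday's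
* share of mono adduct in all that became mono adduct or double product or triple product or tetra adduct, Tuesday's



Next I needed the curve's start. From the first usable readings, the mono adduct step gave 0.131 M⁻¹ h⁻¹ in the alpha run and 1.67 M⁻¹ h⁻¹ in the theta run. Extending that trend to Thursday's gave 12.3 M⁻¹ h⁻¹, so mono adduct started there at 5.89 h⁻¹ of the charge. That made a time scale of 10.2 min, much shorter than the 3.0 h allowed, so I expected Thursday's to reach its level.

The last theta reading gave, as a reading at 88 °C that I assumed for every flask, the selectivity factor, double step over mono step, ρ = 0.460. With a for starting material left and m for mono adduct, both as fractions of the charge, and the chain stopped at double product, I used: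

m = (a^ρ − a)/(1 − ρ)

a = 1 − (e + m)/2

Starting from two partners per converted starting material, a = 0.400, and putting each answer back in, I got:

a = 0.163, then 0.149

In this reckoning mono adduct crests at a = 0.237, so I put Thursday's past its top, at an estimated share of 58.2%. For Sunday's, ignoring the fall in partner, a = 0.743 gave 93.1%, above Thursday's. Friday's and Tuesday's I placed between them.

The forecast named Sunday's, with 95.5%, 64%, 85% and 70% in the order asked, its Thursday's figure standing above mine: “The coolest flask, Sunday's, is best.”

The flasks gave 91.6% for Sunday's, 64.3% for Thursday's, 77.1% for Friday's and 64.7% for Tuesday's, so Sunday's was best.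

    starting material + partner → mono adduct (k = 0.0170 M⁻¹ min⁻¹, Ea = 91.0 kJ mol⁻¹)
    partner + triple product → tetra adduct (k = 0.0170 M⁻¹ min⁻¹, Ea = 76.0 kJ mol⁻¹)
    partner + double product → triple product (k = 0.0280 M⁻¹ min⁻¹, Ea = 89.0 kJ mol⁻¹)
    starting material ⇌ dormant form (K = 0.510, k = 0.00270 min⁻¹, Ea = 123 kJ mol⁻¹, ΔH = −15.0 kJ mol⁻¹)
    partner + mono adduct → double product (k = 0.00820 M⁻¹ min⁻¹, Ea = 86.0 kJ mol⁻¹)
    (constants at 80 °C)

Thursday's ended with 0.0131% of its partner unbound. Counting each product by the partner it holds gives 1.20 of the starting material charged, which is e again. Sunday's still held 75.5% of its partner at 3.00 h, and the time given is a part of its lead: left until 30.0 h, its share falls from 91.6% to 64.7%, against 64.3% for Thursday's at that time.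

The neighbour of Thursday's charged with 0.68 M of starting material has e = 0.706, and the same rounds give a = 0.488, then 0.433, and a share of 80.8%. That flask gave 78.9%, with partner at 0%.

(The numbers in the tables are calculated with constants of no real substance; scatter was added.)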